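The meeting opened on a trap: counting the whole substrate charge as product to come, when Tuesday's and Saturday's flasks hold 0.190 M of coupling partner against 0.20 M of substrate.

| setting | delta | beta | Tuesday's | Saturday's |
|---|---|---|---|---|
| substrate | 0.20 M | 0.20 M | 0.20 M | 0.20 M |
| coupling partner | 0.13 M | 0.29 M | 0.190 M | 0.190 M |
| remark | run made earlier | run made earlier |  |  |
| time |  |  | 8.0 h | 25 h |

| run | time / h | isomer of the product / % | substrate / % | intermediate B / % | target / % |
|---|---|---|---|---|---|
| delta | 0.667 | 0.6 | 65.0 | 2.7 | 13.4 |
| delta | 2.00 | 6.1 | 51.2 | 4.9 | 29.4 |
| delta | 4.00 | 16.6 | 42.5 | 5.7 | 32.0 |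
| delta | 6.00 | 27.1 | 39.1 | 5.6 | 27.6 |
| delta | 8.00 | 34.6 | 37.3 | 5.8 | 22.4 |
| beta | 0.667 | 1.2 | 38.3 | 5.6 | 24.2 |
| beta | 2.00 | 10.7 | 18.6 | 7.5 | 50.3 |
| beta | 4.00 | 28.4 | 7.9 | 9.1 | 51.1 |
| beta | 6.00 | 43.4 | 3.6 | 8.3 | 42.6 |
| beta | 8.00 | 55.3 | 2.0 | 8.4 | 33.2 |

(standard deviation of a reading: 0.3 percentage points)

1. which of these there is most of at the end, counted by the substrate in it, Tuesday's (intermediate B / target / substrate / isomer of the product)
2. which of these there is most of at the end, counted by the substrate in it, Saturday's (intermediate B / target / substrate / isomer of the product)
3. how much there is at the end of the one of these that leads, in percent of the substrate charged: Tuesday's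
4. how much there is at the end of the one of these that leads, in percent of the substrate charged: Saturday's

The first speaker pointed to the delta run. Its substrate stood at 37.3% after 8.00 h, a little more than the 35.0% that one-to-one use of coupling partner leaves. In the beta run, with coupling partner in excess, substrate fell to 2.0%. She therefore proposed to carry the room, 95.0% for Tuesday's and Saturday's: the coupling partner charged over the substrate charged, which is the share of substrate that this limiting reagent can convert.

The second speaker added that isomer of the product made up 55.2% of the converted substrate in the delta run and 56.4% in the beta run at 8.00 h, despite their different charges. He proposed to take 55.8% for Tuesday's.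

The secretary's own first round, room times share, gave 53.0% of isomer of the product for Tuesday's, with the room full. Going round again, she noted that the delta run's substrate still stood above its one-to-one floor after 8.00 h, so she expected less for Tuesday's.

The forecast gave less for Tuesday's: isomer of the product leading on Tuesday's at 46.5% (44.5% to 48.5%), and isomer of the product on Saturday's at 77% (73% to 81.5%). Its grounds included this: “For 95% partner this leaves about 15.5% substrate at 8 h and about 8% at 25 h.” At the carried share, its Tuesday figure means 83.3% converted, less than the room, so the meeting accepted it.

Tuesday's flask gave 46.1% of isomer of the product and Saturday's 77.3% of isomer of the product, each inside the forecast's range.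

    substrate + coupling partner ⇌ intermediate A (K = 7.60 /M, k = 0.00290 /M/s)
    intermediate A → target (k = 3.60 × 10⁻⁴ /s)
    substrate + coupling partner ⇌ intermediate B (K = 13.0 /M, k = 1.80 × 10⁻⁴ /M/s)
    target ⇌ isomer of the product (K = 11.0, k = 4.90 × 10⁻⁵ /s)

Saturday's flask kept 8.41% of substrate, so 91.6% was converted, less than the room, and isomer of the product held 84.4% of that. The neighbouring flask, like Saturday's but with 0.80 M of substrate, has a room of 23.8%. That reckons 76.2% of substrate left and, at Saturday's share, 20.1% of isomer of the product. That neighbouring flask holds 20.4% of isomer of the product, with coupling partner at 0.057% of its charge and substrate leading at 76.3%.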